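**Plan** (numbering: the main chain C1–C12 runs from the acetoxymethylene of the ring C5 side chain (C1) through the ring carbons C5 (stereocentre), C6 (ring CH=) and C7 (ring carbon bearing the lactone carbonyl C13) to the other acetoxymethylene (C12))
- Retrosynthetic cuts, in order: the two O‑acetyl bonds; C10=C11 (Wittig); C7–C8 together with the ring O–C13 bond, which gives a (4S)‑4‑hydroxy‑2‑ynoate (C1–C7, C13) and allyl alcohol (C8–C10); then C7–C13, C1–C2 with C3–CH3, and C4–C5.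
- Forward: C4–C5 (propargylation), C3–CH3 and C2–C1 (carboalumination, formaldehyde), C7–C13 (acetylide acylation), C7–C8 with closure of the only ring (the butenolide), C10=C11, acetates.
- Enabling feature: the ring atoms C5–C6=C7–C13(=O)–O are the cis adduct of hydrogen and carbon across the C6≡C7 bond of a γ‑hydroxy‑ynoate, and C10 can be carried as a carbonyl. A ruthenium‑catalysed alkene–alkyne coupling with allyl alcohol therefore makes the C7–C8 bond, the ring and the C10 aldehyde in one redox‑neutral operation.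
- Stereochemistry: C5 (S) comes from a chiral phosphoric acid‑catalysed propargylboration and is not touched afterwards; (E)‑C2=C3 from cis‑carboalumination; (E)‑C10=C11 from a stabilised ylide.

Key step: step 6

Remark on the chemistry: the sense of induction in step 1 is assumed to follow the usual model for this catalyst class; the acid antipode that gives the (S)‑carbinol is used (written here as (S)‑TRIP), and nothing else changes if it proves to be the other one.

Step 1
Reactants: 1 3‑(trimethylsilyl)prop‑2‑ynal; 2 allenylboronic acid pinacol ester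
Product: 4 (S)‑1‑(trimethylsilyl)hexa‑1,5‑diyn‑3‑ol, via pinacol borate 3 (not isolated)
Conditions: (S)‑TRIP [(S)‑3,3′‑bis(2,4,6‑triisopropylphenyl)‑1,1′‑binaphthyl‑2,2′‑diyl hydrogen phosphate] (10 mol %), 4 Å MS, toluene, −20 °C; aq. NaHCO3 work‑up
Reagents that add atoms: none
Why: Chiral phosphoric acid‑catalysed propargylboration, in which the allenylboronate adds through a closed six‑membered transition state while the acid activates the boronate and differentiates the aldehyde faces, should set the C5 stereocentre as (S) under catalyst control, and the borate 3 is hydrolysed on work‑up.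

Step 2
Reactants: 4 (S)‑1‑(trimethylsilyl)hexa‑1,5‑diyn‑3‑ol
Product: 7 (S,E)‑3‑methyl‑7‑(trimethylsilyl)hept‑2‑en‑6‑yne‑1,5‑diol, via alkenylalane 5 (not isolated), via lithium alanate 6 (not isolated)
Conditions: AlMe3 (3 equiv), Cp2ZrCl2 (0.5 equiv), CH2Cl2, 0 °C → rt; evaporate; n‑BuLi, THF, −78 °C; (CH2O)n, −78 °C → rt; 1 M HCl, 0 °C
Reagents that add atoms: trimethylaluminium C[Al](C)C; paraformaldehyde (as formaldehyde) C=O
Why: Zirconium‑catalysed Negishi carboalumination should add methyl and aluminium cis across the terminal alkyne only (methyl to the internal carbon, the silylalkyne being inert), and hydroxymethylation of the derived alanate by formaldehyde with retention fixes the (E)‑C2=C3 geometry without forming a stereocentre.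

Step 3
Reactants: 7 (S,E)‑3‑methyl‑7‑(trimethylsilyl)hept‑2‑en‑6‑yne‑1,5‑diol
Product: 8 (S,E)‑1,5‑bis(tert‑butyldimethylsilyloxy)‑3‑methyl‑7‑(trimethylsilyl)hept‑2‑en‑6‑yne
Conditions: TBSCl (2.5 equiv), imidazole, DMF, rt
Reagents that add atoms: tert‑butyldimethylsilyl chloride CC(C)(C)[Si](C)(C)Cl
Why: Standard silylation of both hydroxyl groups masks them against the organolithium and the chloroformate of the next step.

Step 4
Reactants: 8 (S,E)‑1,5‑bis(tert‑butyldimethylsilyloxy)‑3‑methyl‑7‑(trimethylsilyl)hept‑2‑en‑6‑yne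
Product: 10 ethyl (4S,6E)‑4,8‑bis(tert‑butyldimethylsilyloxy)‑6‑methyloct‑6‑en‑2‑ynoate, via lithium acetylide 9 (not isolated)
Conditions: MeLi·LiBr, THF, 0 °C → rt; then ClCO2Et, −78 → 0 °C
Reagents that add atoms: ethyl chloroformate CCOC(=O)Cl
Why: Methyllithium should cleave the C(sp)–Si bond of the trimethylsilyl alkyne to the lithium acetylide 9, which is C‑acylated by the chloroformate (acetylide acylation) while the silyl ethers and the C5 centre are unaffected.

Step 5
Reactants: 10 ethyl (4S,6E)‑4,8‑bis(tert‑butyldimethylsilyloxy)‑6‑methyloct‑6‑en‑2‑ynoate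
Product: 11 ethyl (4S,6E)‑4,8‑dihydroxy‑6‑methyloct‑6‑en‑2‑ynoate
Conditions: HF·pyridine, THF–pyridine, 0 °C → rt
Reagents that add atoms: none
Why: Acidic fluoride desilylation should free both hydroxyl groups without base, so that the ynoate and the propargylic C5 centre are not disturbed.

Step 6
Reactants: 11 ethyl (4S,6E)‑4,8‑dihydroxy‑6‑methyloct‑6‑en‑2‑ynoate; 12 allyl alcohol
Product: 14 3‑[(5S)‑5‑[(2E)‑4‑hydroxy‑2‑methylbut‑2‑en‑1‑yl]‑2‑oxo‑2,5‑dihydrofuran‑3‑yl]propanal, via acyclic hydroxy enoate 13 (not isolated)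
Conditions: CpRu(cod)Cl (10 mol %), NH4PF6 (20 mol %), allyl alcohol (3 equiv), DMF–H2O (3:1), 80 °C
Reagents that add atoms: none
Why: Ruthenium‑catalysed alkene–alkyne coupling (Alder‑ene type) in its redox‑isomerising form: the CpRu cation binds the C6≡C7 triple bond of 11 and the vinyl group of 12, oxidative cyclisation gives a ruthenacyclopentene in which the terminal CH2 of 12 (C8) is bonded to the ester‑bearing alkyne carbon C7, β‑hydride elimination of the carbinol C10–H gives an enol ruthenium hydride, and C6–H reductive elimination followed by enol‑to‑aldehyde tautomerisation releases 13. The closest known reactions are the ruthenium‑catalysed α‑alkylation of 4‑hydroxy‑2‑alkynoates with terminal alkenes to butenolides and the coupling of alkynes with allyl alcohols to γ,δ‑unsaturated carbonyl compounds. The butenolide closes by 5‑exo‑trig acyl substitution of the C5 hydroxyl on the ester carbonyl with loss of ethanol, which is possible because the cis addition places C5 and the ester on the same side of the new C6=C7 bond. No stereocentre is formed, and C5 is not touched under these neutral conditions. The step needs C–C bond formation at C7 and not at C6, which the 4‑hydroxy‑2‑ynoate motif is known to impose; bonding through the unsubstituted alkene carbon, which the metallacycle and the β‑hydride elimination require; and reaction of the monosubstituted alkene of 12 in preference to the trisubstituted C2=C3 alkene, which this catalyst does not engage.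

Step 7
Reactants: 14 3‑[(5S)‑5‑[(2E)‑4‑hydroxy‑2‑methylbut‑2‑en‑1‑yl]‑2‑oxo‑2,5‑dihydrofuran‑3‑yl]propanal
Product: 15 (2E)‑5‑[(5S)‑5‑[(2E)‑4‑hydroxy‑2‑methylbut‑2‑en‑1‑yl]‑2‑oxo‑2,5‑dihydrofuran‑3‑yl]‑2‑methylpent‑2‑enal
Conditions: Ph3P=C(CH3)CHO (1.3 equiv), toluene, 80 °C
Reagents that add atoms: 2‑(triphenylphosphoranylidene)propanal CC(C=O)=P(c1ccccc1)(c1ccccc1)c1ccccc1
Why: Wittig olefination with the formyl‑stabilised ylide should be (E)‑selective, react with the aldehyde only and not with the lactone carbonyl, and be too weakly basic to epimerise C5.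

Step 8
Reactants: 15 (2E)‑5‑[(5S)‑5‑[(2E)‑4‑hydroxy‑2‑methylbut‑2‑en‑1‑yl]‑2‑oxo‑2,5‑dihydrofuran‑3‑yl]‑2‑methylpent‑2‑enal
Product: 16 (5S)‑5‑[(2E)‑4‑hydroxy‑2‑methylbut‑2‑en‑1‑yl]‑3‑[(3E)‑5‑hydroxy‑4‑methylpent‑3‑en‑1‑yl]furan‑2(5H)‑one
Conditions: NaBH4, CeCl3·7H2O, MeOH, −78 → −40 °C
Reagents that add atoms: none
Why: Luche reduction should give clean 1,2‑reduction of the enal at low temperature, at which the α‑substituted butenolide is not reduced.

Step 9
Reactants: 16 (5S)‑5‑[(2E)‑4‑hydroxy‑2‑methylbut‑2‑en‑1‑yl]‑3‑[(3E)‑5‑hydroxy‑4‑methylpent‑3‑en‑1‑yl]furan‑2(5H)‑one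
Product: 17 (2E)‑4‑[(2S)‑4‑[(3E)‑5‑acetoxy‑4‑methylpent‑3‑en‑1‑yl]‑5‑oxo‑2,5‑dihydrofuran‑2‑yl]‑3‑methylbut‑2‑en‑1‑yl acetate
Conditions: Ac2O, pyridine, DMAP (cat.), CH2Cl2, 0 °C
Reagents that add atoms: acetic anhydride CC(=O)OC(C)=O
Why: Acetylation of the two primary allylic alcohols under a mild amine base should complete the target without epimerising C5.

**Compound list**
1 | 3‑(trimethylsilyl)prop‑2‑ynal | C[Si](C)(C)C#CC=O | starting material
2 | allenylboronic acid pinacol ester | C=C=CB1OC(C)(C)C(C)(C)O1 | starting material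
3 | (S)‑4,4,5,5‑tetramethyl‑2‑{[1‑(trimethylsilyl)hexa‑1,5‑diyn‑3‑yl]oxy}‑1,3,2‑dioxaborolane | C#CC[C@H](OB1OC(C)(C)C(C)(C)O1)C#C[Si](C)(C)C | intermediate
4 | (S)‑1‑(trimethylsilyl)hexa‑1,5‑diyn‑3‑ol | C#CC[C@H](O)C#C[Si](C)(C)C | intermediate
5 | (S,E)‑alkenyldimethylalane, O‑dimethylaluminium alkoxide of the C2‑aluminated 3‑methyl‑7‑(trimethylsilyl)hept‑2‑en‑6‑yn‑5‑ol | C[Al](C)/C=C(\C)C[C@H](O[Al](C)C)C#C[Si](C)(C)C | intermediate
6 | lithium butyl(dimethyl)alkenylalanate derived from 5 | [Li+].CCCC[Al-](C)(C)/C=C(\C)C[C@H](O[Al](C)C)C#C[Si](C)(C)C | intermediate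
7 | (S,E)‑3‑methyl‑7‑(trimethylsilyl)hept‑2‑en‑6‑yne‑1,5‑diol | OC/C=C(\C)C[C@H](O)C#C[Si](C)(C)C | intermediate
8 | (S,E)‑1,5‑bis(tert‑butyldimethylsilyloxy)‑3‑methyl‑7‑(trimethylsilyl)hept‑2‑en‑6‑yne | CC(C)(C)[Si](C)(C)OC/C=C(\C)C[C@H](O[Si](C)(C)C(C)(C)C)C#C[Si](C)(C)C | intermediate
9 | lithium acetylide of (S,E)‑3,7‑bis(tert‑butyldimethylsilyloxy)‑5‑methylhept‑5‑en‑1‑yne | CC(C)(C)[Si](C)(C)OC/C=C(\C)C[C@H](O[Si](C)(C)C(C)(C)C)C#C[Li] | intermediate
10 | ethyl (4S,6E)‑4,8‑bis(tert‑butyldimethylsilyloxy)‑6‑methyloct‑6‑en‑2‑ynoate | CC(C)(C)[Si](C)(C)OC/C=C(\C)C[C@H](O[Si](C)(C)C(C)(C)C)C#CC(=O)OCC | intermediate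
11 | ethyl (4S,6E)‑4,8‑dihydroxy‑6‑methyloct‑6‑en‑2‑ynoate | OC/C=C(\C)C[C@H](O)C#CC(=O)OCC | intermediate
12 | allyl alcohol | C=CCO | starting material
13 | ethyl (2Z,4S,6E)‑4,8‑dihydroxy‑6‑methyl‑2‑(3‑oxopropyl)octa‑2,6‑dienoate | OC/C=C(\C)C[C@H](O)/C=C(/CCC=O)C(=O)OCC | intermediate
14 | 3‑[(5S)‑5‑[(2E)‑4‑hydroxy‑2‑methylbut‑2‑en‑1‑yl]‑2‑oxo‑2,5‑dihydrofuran‑3‑yl]propanal | OC/C=C(\C)C[C@H]1C=C(CCC=O)C(=O)O1 | intermediate
15 | (2E)‑5‑[(5S)‑5‑[(2E)‑4‑hydroxy‑2‑methylbut‑2‑en‑1‑yl]‑2‑oxo‑2,5‑dihydrofuran‑3‑yl]‑2‑methylpent‑2‑enal | OC/C=C(\C)C[C@H]1C=C(CC/C=C(\C)C=O)C(=O)O1 | intermediate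
16 | (5S)‑5‑[(2E)‑4‑hydroxy‑2‑methylbut‑2‑en‑1‑yl]‑3‑[(3E)‑5‑hydroxy‑4‑methylpent‑3‑en‑1‑yl]furan‑2(5H)‑one | OC/C=C(\C)C[C@H]1C=C(CC/C=C(\C)CO)C(=O)O1 | intermediate
17 | (2E)‑4‑[(2S)‑4‑[(3E)‑5‑acetoxy‑4‑methylpent‑3‑en‑1‑yl]‑5‑oxo‑2,5‑dihydrofuran‑2‑yl]‑3‑methylbut‑2‑en‑1‑yl acetate | CC(=O)OC/C=C(\C)C[C@H]1C=C(CC/C=C(\C)COC(C)=O)C(=O)O1 | target

**Step count:** 9 steps in total. **Longest linear sequence:** 9 steps (from 1).

**Steps most likely to fail**

Step 6. What may go wrong: loss of regiocontrol in the oxidative cyclisation (C–C bond formation at C6 instead of C7), competing ruthenium‑mediated redox isomerisation of allyl alcohol or of the propargylic carbinol, and degradation of the aldehyde at 80 °C. The fallback sets out from 11 and returns at 14, and forms the same C7–C8 bond by cross‑coupling. Palladium‑catalysed cis‑hydrostannation of 11 (Bu3SnH, Pd(PPh3)4, THF, rt) should place tin on the ester‑bearing carbon, and the adduct should lactonise to (5S)‑5‑[(2E)‑4‑hydroxy‑2‑methylbut‑2‑en‑1‑yl]‑3‑(tributylstannyl)furan‑2(5H)‑one F1. Iododestannylation (I2, CH2Cl2, 0 °C) should give (5S)‑5‑[(2E)‑4‑hydroxy‑2‑methylbut‑2‑en‑1‑yl]‑3‑iodofuran‑2(5H)‑one F2. B‑alkyl Suzuki–Miyaura coupling of F2 with 9‑(3,3‑diethoxypropyl)‑9‑borabicyclo[3.3.1]nonane F3 (made from acrolein diethyl acetal and 9‑BBN‑H in THF; coupling with PdCl2(dppf), AsPh3, Cs2CO3, DMF–THF–H2O, rt) should give (5S)‑3‑(3,3‑diethoxypropyl)‑5‑[(2E)‑4‑hydroxy‑2‑methylbut‑2‑en‑1‑yl]furan‑2(5H)‑one F4. Acetal hydrolysis (PPTS, acetone–H2O) then gives 14.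

Step 1. What may go wrong: insufficient facial discrimination, because uncatalysed background addition of the allenylboronate to the very electrophilic ynal can erode the enantiomeric purity. The fallback sets out from 1 and returns at 4, and replaces asymmetric catalysis by resolution. Zinc‑mediated Barbier propargylation of 1 (propargyl bromide, Zn, THF, 0 °C) should give racemic 1‑(trimethylsilyl)hexa‑1,5‑diyn‑3‑ol F5. Lipase‑catalysed transesterification (lipase PS from Burkholderia cepacia, vinyl acetate, hexane, rt) is expected, by the empirical rule for secondary alcohols, to acylate the (R)‑antipode to (R)‑1‑(trimethylsilyl)hexa‑1,5‑diyn‑3‑yl acetate F6 and to leave the (S)‑alcohol 4, which is separated by chromatography.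

Step 2. What may go wrong: incomplete hydroxymethylation of the alkenylaluminium species (protodealumination on work‑up) or competing metallation of the terminal alkyne. The fallback sets out from 4 and returns at 7, and introduces C1 by cross‑coupling. Carboalumination of 4 to the alkenylalane 5 as in step 2, followed by an iodine quench (I2, THF, −30 °C), should give (S,E)‑6‑iodo‑5‑methyl‑1‑(trimethylsilyl)hex‑5‑en‑1‑yn‑3‑ol F7. Stille coupling of F7 with (tributylstannyl)methanol (Pd(PPh3)4, toluene, 90 °C) should then give 7.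

**Further compounds**
F1 | step 6 | (5S)‑5‑[(2E)‑4‑hydroxy‑2‑methylbut‑2‑en‑1‑yl]‑3‑(tributylstannyl)furan‑2(5H)‑one | OC/C=C(\C)C[C@H]1C=C([Sn](CCCC)(CCCC)CCCC)C(=O)O1
F2 | step 6 | (5S)‑5‑[(2E)‑4‑hydroxy‑2‑methylbut‑2‑en‑1‑yl]‑3‑iodofuran‑2(5H)‑one | OC/C=C(\C)C[C@H]1C=C(I)C(=O)O1
F3 | step 6 | 9‑(3,3‑diethoxypropyl)‑9‑borabicyclo[3.3.1]nonane | CCOC(CCB1C2CCCC1CCC2)OCC
F4 | step 6 | (5S)‑3‑(3,3‑diethoxypropyl)‑5‑[(2E)‑4‑hydroxy‑2‑methylbut‑2‑en‑1‑yl]furan‑2(5H)‑one | OC/C=C(\C)C[C@H]1C=C(CCC(OCC)OCC)C(=O)O1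
F5 | step 1 | rac‑1‑(trimethylsilyl)hexa‑1,5‑diyn‑3‑ol | C#CCC(O)C#C[Si](C)(C)C
F6 | step 1 | (R)‑1‑(trimethylsilyl)hexa‑1,5‑diyn‑3‑yl acetate | C#CC[C@@H](OC(C)=O)C#C[Si](C)(C)C
F7 | step 2 | (S,E)‑6‑iodo‑5‑methyl‑1‑(trimethylsilyl)hex‑5‑en‑1‑yn‑3‑ol | I/C=C(\C)C[C@H](O)C#C[Si](C)(C)C
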